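## Retrosynthetic overview

1. Target ⇐ cage tetraol: the C3 acetate/C4 hydroxyl pair comes from regioselective opening of a cyclic orthoacetate, the C11 acetate from acetate capture of the nortricyclyl cation, and the cis-diol from a top-face epoxide by CO2 insertion.
2. Cyclopropane (last ring) ⇐ intramolecular cyclopropanation of an α-diazo ethyl ketone on C6 onto the ring B cyclopentene.
3. Ring B ⇐ ring-closing metathesis of trans allyl/vinyl groups on ring A; the ring A alkene is masked, and its top face addressed, by iodolactonisation from the C12 acid.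
4. Ring A with the contiguous quaternary carbons C5/C6/C1 ⇐ Ireland–Claisen ring contraction of a 6-alkenyl δ-lactone, which transfers chirality from C3 to C6.
5. δ-Lactone ⇐ enantioselective vinylogous aldol union of a dioxinone dienolate (C11, C6, C1, C2) with 3-methylbut-2-enal (C3–C5 plus both methyls), then triflate/Stille, cuprate and allylation. Ring order: lactone → A → B → cyclopropane.

Assumption: the Ti–(R)-BINOL catalyst delivers the dienolate to the Re face of the aldehyde, as in related Ti–BINOL carbonyl additions.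

Atom labels used throughout (they follow the target): C1 = quaternary carbon bearing C12H2O; C2 = CH2; C3 = CH(O); C4 = CH(O); C5 = CMe2; C6 = cage bridgehead; C7 = CH2; C8, C9 = cyclopropane CH; C10 = cyclopropane C–CH3; C11 = CH(O). Ring A = C1–C6; ring B = C6–C7–C8–C9–C1. "Top face" of ring A = the face carrying C12, C7, O3 and O4.

## Route

Step 1
Reactants: 1 2,2,6-trimethyl-4H-1,3-dioxin-4-one
Product: 2 2,2-dimethyl-6-methylidene-4-(trimethylsilyloxy)-1,3-diox-4-ene
Conditions: LiN(iPr)2, THF, −78 °C; TMSCl, −78 → 0 °C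
Reagents that add atoms: chlorotrimethylsilane, C[Si](C)(C)Cl
Why: γ-Deprotonation of the vinylogous ester and O-silylation (silyl dienol ether formation) give the dienolate equivalent needed for a vinylogous Mukaiyama aldol.

Step 2
Reactants: 2 2,2-dimethyl-6-methylidene-4-(trimethylsilyloxy)-1,3-diox-4-ene; 3 3-methylbut-2-enal
Product: 5 6-[(2R)-2-hydroxy-4-methylpent-3-enyl]-2,2-dimethyl-4H-1,3-dioxin-4-one, via silyl ether 4 (not isolated)
Conditions: Ti(OiPr)4 (20 mol %), (R)-BINOL (20 mol %), 4 Å MS, THF, −78 → −20 °C; then 1 M HCl, THF, 0 °C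
Reagents that add atoms: none
Why: Vinylogous Mukaiyama aldol reaction in which the chiral Ti–BINOL Lewis acid binds the aldehyde and exposes its Re face to the γ-carbon of 2, setting the (R)-carbinol centre (C3) that later relays chirality to C6 and C1.

Step 3
Reactants: 5 6-[(2R)-2-hydroxy-4-methylpent-3-enyl]-2,2-dimethyl-4H-1,3-dioxin-4-one
Product: 7 (6R)-6-(2-methylprop-1-enyl)oxane-2,4-dione, via acylketene 6 (not isolated)
Conditions: toluene (0.01 M), 110 °C
Reagents that add atoms: none
Why: Thermal retro-[4+2] loss of acetone gives an acylketene that is trapped by the δ-hydroxyl (intramolecular ketene acylation/lactonisation) without touching C3.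

Step 4
Reactants: 7 (6R)-6-(2-methylprop-1-enyl)oxane-2,4-dione
Product: 8 (6R)-6-(2-methylprop-1-enyl)-2-oxo-5,6-dihydro-2H-pyran-4-yl trifluoromethanesulfonate
Conditions: Tf2O, Et3N, CH2Cl2, −78 °C
Reagents that add atoms: trifluoromethanesulfonic anhydride, O=S(=O)(OS(=O)(=O)C(F)(F)F)C(F)(F)F
Why: O-Triflation of the enolised β-keto lactone (enol sulfonylation) gives a vinylogous acyl triflate primed for cross-coupling.

Step 5
Reactants: 8 (6R)-6-(2-methylprop-1-enyl)-2-oxo-5,6-dihydro-2H-pyran-4-yl trifluoromethanesulfonate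
Product: 9 (6R)-4-(hydroxymethyl)-6-(2-methylprop-1-enyl)-5,6-dihydro-2H-pyran-2-one
Conditions: Bu3SnCH2OH, Pd2(dba)3 (2.5 mol %), P(2-furyl)3 (10 mol %), NMP, 50 °C
Reagents that add atoms: (tributylstannyl)methanol, CCCC[Sn](CCCC)(CCCC)CO
Why: Stille cross-coupling, in which zerovalent palladium inserts readily into the vinylogous acyl triflate and the α-oxygenated CH2OH group transfers from tin in preference to butyl.

Step 6
Reactants: 9 (6R)-4-(hydroxymethyl)-6-(2-methylprop-1-enyl)-5,6-dihydro-2H-pyran-2-one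
Product: 10 (6R)-4-[(tert-butyldimethylsilyloxy)methyl]-6-(2-methylprop-1-enyl)-5,6-dihydro-2H-pyran-2-one
Conditions: TBSCl, imidazole, DMF, rt
Reagents that add atoms: tert-butyldimethylsilyl chloride, CC(C)(C)[Si](C)(C)Cl
Why: Standard silyl ether formation (silylation) masks the primary allylic alcohol for the organometallic steps.

Step 7
Reactants: 10 (6R)-4-[(tert-butyldimethylsilyloxy)methyl]-6-(2-methylprop-1-enyl)-5,6-dihydro-2H-pyran-2-one
Product: 12 (4R,6R)-4-[(tert-butyldimethylsilyloxy)methyl]-4-ethenyl-6-(2-methylprop-1-enyl)oxan-2-one (ethenyl trans and CH2OTBS cis to the propenyl group), via silyl ketene acetal 11 (not isolated)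
Conditions: CH2=CHMgBr, CuBr·SMe2 (10 mol %), TMSCl, THF, −78 → −40 °C; then 1 M HCl
Reagents that add atoms: vinylmagnesium bromide, C=C[Mg]Br
Why: TMSCl-accelerated copper-catalysed conjugate addition proceeds by axial attack anti to the C3 propenyl group, so vinyl enters trans to it and the new C1 quaternary centre carries CH2OTBS cis to the propenyl group.

Step 8
Reactants: 12 (4R,6R)-4-[(tert-butyldimethylsilyloxy)methyl]-4-ethenyl-6-(2-methylprop-1-enyl)oxan-2-one
Product: 13 3-allyl-4-[(tert-butyldimethylsilyloxy)methyl]-4-ethenyl-6-(2-methylprop-1-enyl)oxan-2-one (ring centres C1 and C3 as in 12; epimer mixture at the allyl-bearing C6)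
Conditions: LiN(iPr)2, THF, −78 °C; allyl bromide, DMPU, −78 → −20 °C
Reagents that add atoms: allyl bromide, C=CCBr
Why: Lactone enolate alkylation with a reactive allylic halide; the C6 configuration is irrelevant because this carbon is enolised in the next step.

Step 9
Reactants: 13 3-allyl-4-[(tert-butyldimethylsilyloxy)methyl]-4-ethenyl-6-(2-methylprop-1-enyl)oxan-2-one
Product: 16 (1R,6S)-6-[(tert-butyldimethylsilyloxy)methyl]-6-ethenyl-2,2-dimethyl-1-(prop-2-enyl)cyclohex-3-ene-1-carboxylic acid (CO2H anti to CH2OTBS; allyl trans to ethenyl), via silyl ketene acetal 14 (not isolated), via silyl ester 15 (not isolated)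
Conditions: KN(SiMe3)2, TMSCl, Et3N, THF, −78 → 20 °C; toluene, 110 °C; then 1 M HCl
Reagents that add atoms: none
Why: Ireland–Claisen rearrangement in its ring-contracting form, in which the propenyl terminus bonds to C6 suprafacially through a boat transition state, transferring the C3 configuration to quaternary C6 (allyl trans to vinyl, CO2H anti to CH2OTBS) while creating the C5 gem-dimethyl carbon and the C3=C4 alkene.

Step 10
Reactants: 16 (1R,6S)-6-[(tert-butyldimethylsilyloxy)methyl]-6-ethenyl-2,2-dimethyl-1-(prop-2-enyl)cyclohex-3-ene-1-carboxylic acid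
Product: 17 1-[(1R,6S)-6-[(tert-butyldimethylsilyloxy)methyl]-6-ethenyl-2,2-dimethyl-1-(prop-2-enyl)cyclohex-3-en-1-yl]propan-1-one
Conditions: EtLi (3.5 equiv), Et2O, 0 → 25 °C; aq NH4Cl
Reagents that add atoms: ethyllithium, [Li]CC
Why: Organolithium addition to the lithium carboxylate gives a dilithio gem-diolate that cannot over-add and collapses to the ethyl ketone on work-up (carboxylate-to-ketone synthesis).

Step 11
Reactants: 17 1-[(1R,6S)-6-[(tert-butyldimethylsilyloxy)methyl]-6-ethenyl-2,2-dimethyl-1-(prop-2-enyl)cyclohex-3-en-1-yl]propan-1-one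
Product: 18 1-[3a-[(tert-butyldimethylsilyloxy)methyl]-7,7-dimethyl-3a,4,7,7a-tetrahydro-1H-inden-7a-yl]propan-1-one (trans ring fusion; propanoyl anti to CH2OTBS)
Conditions: second-generation Grubbs catalyst (H2IMes)(PCy3)Cl2Ru=CHPh (5 mol %), CH2Cl2, 40 °C
Reagents that add atoms: none
Why: Ring-closing metathesis joins the trans-diequatorial allyl and vinyl groups into the trans-fused cyclopentene (ring B) and leaves the hindered internal ring A alkene alone, locking the propanoyl and CH2OTBS groups trans-diaxial.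

Step 12
Reactants: 18 1-[3a-[(tert-butyldimethylsilyloxy)methyl]-7,7-dimethyl-3a,4,7,7a-tetrahydro-1H-inden-7a-yl]propan-1-one
Product: 19 1-[3a-(hydroxymethyl)-7,7-dimethyl-3a,4,7,7a-tetrahydro-1H-inden-7a-yl]propan-1-one (trans-fused)
Conditions: Bu4NF, THF, rt
Reagents that add atoms: none
Why: Fluoride-induced desilylation frees the primary alcohol, and the anti ketone cannot form a hemiketal with it.

Step 13
Reactants: 19 1-[3a-(hydroxymethyl)-7,7-dimethyl-3a,4,7,7a-tetrahydro-1H-inden-7a-yl]propan-1-one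
Product: 21 7,7-dimethyl-7a-propanoyl-1,4,7,7a-tetrahydro-3aH-indene-3a-carboxylic acid (trans-fused; CO2H anti to propanoyl), via aldehyde 20 (not isolated)
Conditions: Dess–Martin periodinane, CH2Cl2, rt; then NaClO2, NaH2PO4, 2-methylbut-2-ene, t-BuOH/H2O, rt
Reagents that add atoms: sodium chlorite, [Na+].[O-]Cl=O
Why: Dess–Martin oxidation to the neopentyl aldehyde followed by Pinnick oxidation gives the C12 acid without touching either alkene.

Step 14
Reactants: 21 7,7-dimethyl-7a-propanoyl-1,4,7,7a-tetrahydro-3aH-indene-3a-carboxylic acid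
Product: 22 iodolactone of 21 (C12 carboxyl closed onto C3 on the top face; iodine on C4 on the bottom face; ring B alkene intact)
Conditions: I2, NaHCO3, THF/H2O, 0 °C, dark
Reagents that add atoms: iodine, II
Why: Iodolactonisation in which the axial C12 carboxylate reaches C3 only from the top face in a 5-exo closure (faster than 4-exo or 5-endo attack on the ring B alkene), so the C3–O bond is fixed on the top face with iodine trans-diaxial at C4 and the ring A alkene is masked.

Step 15
Reactants: 22 iodolactone of 21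
Product: 23 methyl 5,6-epoxy-7,7-dimethyl-7a-propanoyl-1,4,5,6,7,7a-hexahydro-3aH-indene-3a-carboxylate (C3–C4 epoxide on the top face, cis to CO2Me)
Conditions: NaOMe, MeOH, 0 → 25 °C
Reagents that add atoms: sodium methoxide, [Na+].[O-]C
Why: Methanolysis of the strained lactone frees the top-face C3 alkoxide, which displaces the anti iodide (intramolecular Williamson epoxide closure) to give the top-face epoxide.

Step 16
Reactants: 23 methyl 5,6-epoxy-7,7-dimethyl-7a-propanoyl-1,4,5,6,7,7a-hexahydro-3aH-indene-3a-carboxylate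
Product: 24 methyl 5,6-(carbonyldioxy)-7,7-dimethyl-7a-propanoyl-1,4,5,6,7,7a-hexahydro-3aH-indene-3a-carboxylate (cis C3/C4 cyclic carbonate on the top face)
Conditions: CO2 (10 bar), LiBr (10 mol %), NMP, 100 °C
Reagents that add atoms: carbon dioxide, O=C=O
Why: Bromide-catalysed CO2–epoxide cycloaddition, in which bromide opens the epoxide with inversion and the carbonate anion displaces bromide with a second inversion, so both C–O bonds stay on the top face (cis carbonate) whichever carbon is attacked first.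

Step 17
Reactants: 24 methyl 5,6-(carbonyldioxy)-7,7-dimethyl-7a-propanoyl-1,4,5,6,7,7a-hexahydro-3aH-indene-3a-carboxylate
Product: 26 methyl 5,6-(carbonyldioxy)-7a-(2-diazopropanoyl)-7,7-dimethyl-1,4,5,6,7,7a-hexahydro-3aH-indene-3a-carboxylate, via trifluoroacetyl diketone 25 (not isolated)
Conditions: LiN(SiMe3)2, THF, −78 °C; CF3CO2CH2CF3; 5% HCl work-up; then MsN3, Et3N, H2O, MeCN, rt
Reagents that add atoms: methanesulfonyl azide, CS(=O)(=O)N=[N+]=[N-]
Why: Danheiser detrifluoroacetylative diazo transfer, in which Claisen-type trifluoroacetylation of the kinetic enolate activates the only enolisable position for Regitz diazo transfer with loss of the trifluoroacetyl group.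

Step 18
Reactants: 26 methyl 5,6-(carbonyldioxy)-7a-(2-diazopropanoyl)-7,7-dimethyl-1,4,5,6,7,7a-hexahydro-3aH-indene-3a-carboxylate
Product: 27 cage ketone: methyl ester at C12, 11-oxo, 10-methyl, 5,5-dimethyl, top-face 3,4-cyclic carbonate (cyclopropane C8–C9–C10 closed)
Conditions: Cu(acac)2 (5 mol %), toluene, 80 °C, slow addition
Reagents that add atoms: none
Why: Intramolecular cyclopropanation by the copper carbenoid, in which the axial acyl tether can deliver the carbene only to the adjacent face of the ring B alkene, closing the cyclopropane and fixing C8, C9 and C10 from the existing C1 and C6 centres.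

Step 19
Reactants: 27 cage ketone
Product: 28 cage 11-epi alcohol (C11–OH pointing towards C1; otherwise as 27)
Conditions: NaBH4, MeOH/THF, 0 °C
Reagents that add atoms: none
Why: Borohydride reduction of the cage ketone, with hydride entering from the open C7 side because the C2 methylene shields the other face, giving the alcohol with OH towards C1.

Step 20
Reactants: 28 cage 11-epi alcohol
Product: 30 cage 11-acetate (C11–OAc pointing towards C7 as in the target; C12 methyl ester; 3,4-carbonate), via mesylate 29 (not isolated)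
Conditions: MsCl, Et3N, CH2Cl2, −20 °C; then KOAc, AcOH, 40 °C
Reagents that add atoms: potassium acetate, CC(=O)[O-].[K+]
Why: Mesylation then buffered acetolysis (SN1 through the cyclopropylcarbinyl nortricyclyl cation), in which acetate adds to C11 from the open C7 side, anti to the leaving group, installing the acetate with the target configuration whichever alcohol epimer is ionised.

Step 21
Reactants: 30 cage 11-acetate
Product: 31 cage tetraol (C3–OH and C4–OH cis on the top face; C11–OH towards C7; C12H2OH)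
Conditions: LiAlH4, THF, 0 → 65 °C; Fieser work-up
Reagents that add atoms: none
Why: Hydride reduction with LiAlH4 cleaves the carbonate and the acetate and reduces the neopentyl ester, leaving the cyclopropane intact.

Step 22
Reactants: 31 cage tetraol
Product: 32 cage 3,4-O-(1-methoxyethylidene) orthoester diol (C11–OH and C12–OH free)
Conditions: MeC(OMe)3, camphorsulfonic acid (cat.), CH2Cl2, rt
Reagents that add atoms: trimethyl orthoacetate, CC(OC)(OC)OC
Why: Acid-catalysed orthoester exchange selectively forms the five-membered cyclic orthoacetate on the cis-3,4-diol.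

Step 23
Reactants: 32 cage orthoester diol
Product: 33 cage orthoester 11,12-diacetate
Conditions: Ac2O, pyridine, DMAP (cat.), rt
Reagents that add atoms: acetic anhydride, CC(=O)OC(C)=O
Why: DMAP-catalysed acylation esterifies the primary C12 and secondary C11 hydroxyls while the orthoester is stable to base.

Step 24
Reactants: 33 cage orthoester 11,12-diacetate
Product: 34 target CNP0197219.1 (C3, C11 and C12 acetates; free C4–OH)
Conditions: 80% aq AcOH, rt
Reagents that add atoms: water, O
Why: Mild acid hydrolysis of the cyclic orthoester collapses the hemiorthoester to the axial ester (orthoester-mediated regioselective monoacylation), giving the C3 acetate and the free equatorial C4 hydroxyl under non-basic conditions that prevent acyl migration.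

## Compound list

1 | 2,2,6-trimethyl-4H-1,3-dioxin-4-one | CC1=CC(=O)OC(C)(C)O1 | starting material
2 | 2,2-dimethyl-6-methylidene-4-(trimethylsilyloxy)-1,3-diox-4-ene | C=C1C=C(O[Si](C)(C)C)OC(C)(C)O1 | intermediate
3 | 3-methylbut-2-enal | CC(C)=CC=O | starting material
4 | 2,2-dimethyl-6-[(2R)-4-methyl-2-(trimethylsilyloxy)pent-3-enyl]-4H-1,3-dioxin-4-one | CC(C)=C[C@H](O[Si](C)(C)C)CC1=CC(=O)OC(C)(C)O1 | intermediate
5 | 6-[(2R)-2-hydroxy-4-methylpent-3-enyl]-2,2-dimethyl-4H-1,3-dioxin-4-one | CC(C)=C[C@H](O)CC1=CC(=O)OC(C)(C)O1 | intermediate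
6 | (5R)-5-hydroxy-7-methyl-3-oxoocta-1,6-dien-1-one (acylketene) | CC(C)=C[C@H](O)CC(=O)C=C=O | intermediate
7 | (6R)-6-(2-methylprop-1-enyl)oxane-2,4-dione | CC(C)=C[C@H]1CC(=O)CC(=O)O1 | intermediate
8 | (6R)-6-(2-methylprop-1-enyl)-2-oxo-5,6-dihydro-2H-pyran-4-yl trifluoromethanesulfonate | CC(C)=C[C@H]1CC(OS(=O)(=O)C(F)(F)F)=CC(=O)O1 | intermediate
9 | (6R)-4-(hydroxymethyl)-6-(2-methylprop-1-enyl)-5,6-dihydro-2H-pyran-2-one | CC(C)=C[C@H]1CC(CO)=CC(=O)O1 | intermediate
10 | (6R)-4-[(tert-butyldimethylsilyloxy)methyl]-6-(2-methylprop-1-enyl)-5,6-dihydro-2H-pyran-2-one | CC(C)=C[C@H]1CC(CO[Si](C)(C)C(C)(C)C)=CC(=O)O1 | intermediate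
11 | 4-[(tert-butyldimethylsilyloxy)methyl]-4-ethenyl-2-(2-methylprop-1-enyl)-6-(trimethylsilyloxy)-3,4-dihydro-2H-pyran (ring centres as in 12) | C[Si](C)(C)OC1=C[C@](C=C)(CO[Si](C)(C)C(C)(C)C)C[C@H](C=C(C)C)O1 | intermediate
12 | (4R,6R)-4-[(tert-butyldimethylsilyloxy)methyl]-4-ethenyl-6-(2-methylprop-1-enyl)oxan-2-one (ethenyl trans, CH2OTBS cis to the propenyl group) | O=C1C[C@](C=C)(CO[Si](C)(C)C(C)(C)C)C[C@H](C=C(C)C)O1 | intermediate
13 | 3-allyl-4-[(tert-butyldimethylsilyloxy)methyl]-4-ethenyl-6-(2-methylprop-1-enyl)oxan-2-one (epimer mixture at the allyl-bearing carbon) | O=C1C(CC=C)[C@](C=C)(CO[Si](C)(C)C(C)(C)C)C[C@H](C=C(C)C)O1 | intermediate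
14 | 5-allyl-4-[(tert-butyldimethylsilyloxy)methyl]-4-ethenyl-2-(2-methylprop-1-enyl)-6-(trimethylsilyloxy)-3,4-dihydro-2H-pyran | C=CCC1=C(O[Si](C)(C)C)O[C@@H](C=C(C)C)C[C@@]1(C=C)CO[Si](C)(C)C(C)(C)C | intermediate
15 | trimethylsilyl ester of 16 | C[Si](C)(C)OC(=O)[C@]1(CC=C)C(C)(C)C=CC[C@@]1(C=C)CO[Si](C)(C)C(C)(C)C | intermediate
16 | (1R,6S)-6-[(tert-butyldimethylsilyloxy)methyl]-6-ethenyl-2,2-dimethyl-1-(prop-2-enyl)cyclohex-3-ene-1-carboxylic acid | OC(=O)[C@]1(CC=C)C(C)(C)C=CC[C@@]1(C=C)CO[Si](C)(C)C(C)(C)C | intermediate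
17 | 1-[(1R,6S)-6-[(tert-butyldimethylsilyloxy)methyl]-6-ethenyl-2,2-dimethyl-1-(prop-2-enyl)cyclohex-3-en-1-yl]propan-1-one | CCC(=O)[C@]1(CC=C)C(C)(C)C=CC[C@@]1(C=C)CO[Si](C)(C)C(C)(C)C | intermediate
18 | 1-[3a-[(tert-butyldimethylsilyloxy)methyl]-7,7-dimethyl-3a,4,7,7a-tetrahydro-1H-inden-7a-yl]propan-1-one (trans-fused; propanoyl anti to CH2OTBS) | CCC(=O)[C@@]12CC=C[C@@]1(CO[Si](C)(C)C(C)(C)C)CC=CC2(C)C | intermediate
19 | 1-[3a-(hydroxymethyl)-7,7-dimethyl-3a,4,7,7a-tetrahydro-1H-inden-7a-yl]propan-1-one (trans-fused) | CCC(=O)[C@@]12CC=C[C@@]1(CO)CC=CC2(C)C | intermediate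
20 | 7,7-dimethyl-7a-propanoyl-1,4,7,7a-tetrahydro-3aH-indene-3a-carbaldehyde (trans-fused) | CCC(=O)[C@@]12CC=C[C@@]1(C=O)CC=CC2(C)C | intermediate
21 | 7,7-dimethyl-7a-propanoyl-1,4,7,7a-tetrahydro-3aH-indene-3a-carboxylic acid (trans-fused) | CCC(=O)[C@@]12CC=C[C@@]1(C(O)=O)CC=CC2(C)C | intermediate
22 | iodolactone of 21 (C12 carboxyl to O–C3 on the top face; 4-iodo on the bottom face) | CCC(=O)[C@@]12CC=C[C@@]13C[C@H](OC3=O)[C@@H](I)C2(C)C | intermediate
23 | methyl 5,6-epoxy-7,7-dimethyl-7a-propanoyl-1,4,5,6,7,7a-hexahydro-3aH-indene-3a-carboxylate (top-face epoxide) | CCC(=O)[C@@]12CC=C[C@@]1(C(=O)OC)C[C@@H]3O[C@@H]3C2(C)C | intermediate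
24 | methyl 5,6-(carbonyldioxy)-7,7-dimethyl-7a-propanoyl-1,4,5,6,7,7a-hexahydro-3aH-indene-3a-carboxylate (top-face cis carbonate) | CCC(=O)[C@@]12CC=C[C@@]1(C(=O)OC)C[C@@H]3OC(=O)O[C@@H]3C2(C)C | intermediate
25 | 7a-[2-(trifluoroacetyl)propanoyl] analogue of 24 (epimers at the new CH) | CC(C(=O)C(F)(F)F)C(=O)[C@@]12CC=C[C@@]1(C(=O)OC)C[C@@H]3OC(=O)O[C@@H]3C2(C)C | intermediate
26 | methyl 5,6-(carbonyldioxy)-7a-(2-diazopropanoyl)-7,7-dimethyl-1,4,5,6,7,7a-hexahydro-3aH-indene-3a-carboxylate | CC(=[N+]=[N-])C(=O)[C@@]12CC=C[C@@]1(C(=O)OC)C[C@@H]3OC(=O)O[C@@H]3C2(C)C | intermediate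
27 | cage ketone (C12 methyl ester; 11-oxo; top-face 3,4-carbonate) | COC(=O)[C@]12C[C@@H]3OC(=O)O[C@@H]3C(C)(C)[C@]14C[C@@H]1[C@H]2[C@]1(C)C4=O | intermediate
28 | cage 11-epi alcohol (OH towards C1) | COC(=O)[C@]12C[C@@H]3OC(=O)O[C@@H]3C(C)(C)[C@]14C[C@@H]1[C@H]2[C@]1(C)[C@@H]4O | intermediate
29 | cage 11-epi mesylate | COC(=O)[C@]12C[C@@H]3OC(=O)O[C@@H]3C(C)(C)[C@]14C[C@@H]1[C@H]2[C@]1(C)[C@@H]4OS(C)(=O)=O | intermediate
30 | cage 11-acetate (OAc towards C7; C12 methyl ester; 3,4-carbonate) | COC(=O)[C@]12C[C@@H]3OC(=O)O[C@@H]3C(C)(C)[C@]14C[C@@H]1[C@H]2[C@]1(C)[C@H]4OC(C)=O | intermediate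
31 | cage tetraol (3,4-cis diol on the top face; 11-OH towards C7; 12-OH) | OC[C@]12C[C@H](O)[C@H](O)C(C)(C)[C@]13C[C@@H]1[C@H]2[C@]1(C)[C@H]3O | intermediate
32 | cage 3,4-O-(1-methoxyethylidene) orthoester 11,12-diol (orthoester carbon epimers) | OC[C@]12C[C@@H]3OC(C)(OC)O[C@@H]3C(C)(C)[C@]14C[C@@H]1[C@H]2[C@]1(C)[C@H]4O | intermediate
33 | cage 3,4-O-(1-methoxyethylidene) orthoester 11,12-diacetate | CC(=O)OC[C@]12C[C@@H]3OC(C)(OC)O[C@@H]3C(C)(C)[C@]14C[C@@H]1[C@H]2[C@]1(C)[C@H]4OC(C)=O | intermediate
34 | CNP0197219.1 (3,11,12-triacetate with free 4-OH) | CC(=O)OC[C@]12C[C@H](OC(C)=O)[C@H](O)C(C)(C)[C@]13C[C@@H]1[C@H]2[C@]1(C)[C@H]3OC(C)=O | target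

## Step count and risks

Total steps: 24. Longest linear sequence: 24 steps (1 → 34; aldehyde 3 enters at step 2).

Steps most likely to fail:

Step 9 (Ireland–Claisen ring contraction). Three contiguous quaternary carbons are made through a fully substituted ketene acetal, so both enolisation and the boat transition state are congested. The fallback avoids the ester enolate and runs the rearrangement on the neutral cyclic enol ether. Setting out from 13, DIBAL-H at −78 °C gives the lactol F1. MsCl/Et3N followed by warming eliminates it to the 3,4-dihydro-2H-pyran enol ether F2. Heating in o-xylene at 180 °C (sealed tube) effects the thermal Claisen rearrangement through the same boat arrangement to the aldehyde F3. EtMgBr gives the carbinol F4, and Dess–Martin oxidation returns to the route at ketone 17.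

Step 18 (cyclopropanation of the α-methyl diazo ketone). A 1,2-hydride shift to the vinyl ketone can outrun carbene addition. The fallback builds the cyclopropane by two polar bond formations instead of a carbene. Setting out from 24, TMSOTf/Et3N gives the silyl enol ether F5. N-Iodosuccinimide triggers iodo-carbocyclisation (C10 adds to C8 from the tether face, iodine ends anti on C9) to the iodo ketone F6; the C9-attack regioisomer would converge on the same cage. KOtBu then forms the C10 enolate, which displaces the exo iodide (1,3-elimination) and rejoins the route at cage ketone 27.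

Step 20 (acetolysis at C11). The delocalised cation can also be captured at C8 or C9 to give homoallylic acetates. The fallback replaces ionisation by thermodynamic epimerisation of the carbinol. Setting out from 28, reversible hydrogen transfer with (η5-C5Ph5)Ru(CO)2Cl and catalytic KOtBu in toluene at 70 °C equilibrates C11 towards the less congested alcohol F7 (OH towards C7). F7 is separated, the minor epimer recycled, and acetylation (Ac2O, DMAP, pyridine) rejoins the route at 30.

## Further compounds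

F1 | step 9 | 3-allyl-4-[(tert-butyldimethylsilyloxy)methyl]-4-ethenyl-6-(2-methylprop-1-enyl)oxan-2-ol (lactol; anomer and allyl epimers) | OC1C(CC=C)[C@](C=C)(CO[Si](C)(C)C(C)(C)C)C[C@H](C=C(C)C)O1
F2 | step 9 | 5-allyl-4-[(tert-butyldimethylsilyloxy)methyl]-4-ethenyl-2-(2-methylprop-1-enyl)-3,4-dihydro-2H-pyran | C=CCC1=CO[C@@H](C=C(C)C)C[C@@]1(C=C)CO[Si](C)(C)C(C)(C)C
F3 | step 9 | 6-[(tert-butyldimethylsilyloxy)methyl]-6-ethenyl-2,2-dimethyl-1-(prop-2-enyl)cyclohex-3-ene-1-carbaldehyde (configuration as in 16) | O=C[C@]1(CC=C)C(C)(C)C=CC[C@@]1(C=C)CO[Si](C)(C)C(C)(C)C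
F4 | step 9 | 1-[6-[(tert-butyldimethylsilyloxy)methyl]-6-ethenyl-2,2-dimethyl-1-(prop-2-enyl)cyclohex-3-en-1-yl]propan-1-ol (carbinol epimers) | CCC(O)[C@]1(CC=C)C(C)(C)C=CC[C@@]1(C=C)CO[Si](C)(C)C(C)(C)C
F5 | step 18 | trimethylsilyl enol ether of ketone 24 | CC=C(O[Si](C)(C)C)[C@@]12CC=C[C@@]1(C(=O)OC)C[C@@H]3OC(=O)O[C@@H]3C2(C)C
F6 | step 18 | iodo ketone (C10–C8 bond formed; 9-iodo anti; C10 epimers) | COC(=O)[C@]12C[C@@H]3OC(=O)O[C@@H]3C(C)(C)[C@]14C[C@H]([C@@H]2I)C(C)C4=O
F7 | step 20 | cage 11-alcohol with OH towards C7 (C11 epimer of 28) | COC(=O)[C@]12C[C@@H]3OC(=O)O[C@@H]3C(C)(C)[C@]14C[C@@H]1[C@H]2[C@]1(C)[C@H]4O
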